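**Retrosynthetic overview**
1. The seven-membered carbocycle is opened at C7b–C10c to a C2-symmetric stilbene. Acid protonates the styrene to a 2,4-dioxybenzyl cation that closes by Friedel–Crafts alkylation; the same operation removes eight methyl ethers and relaxes cis to trans dihydrofurans.
2. The stilbene arm is cut by a Suzuki disconnection into a C4 bromide and an (E)-styrylboronate made from 2,4-dimethoxybenzaldehyde.
3. Both dihydrofuran rings are disconnected at once (C2–C3 and C5–C6) to a bis(diaryldiazomethane): two-fold enantioselective rhodium-carbene C–H insertion into two 4-methoxybenzyl ether CH2 groups sets four stereocentres under catalyst control.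
4. The bis-diazo compound comes from a bis-hydrazone, and that from a bis-ketone made by two-fold Friedel–Crafts aroylation of 1-bromo-3,5-dimethoxybenzene and O-alkylation with 4-methoxybenzyl chloride.
5. Ring order: central arene (bought), then the two dihydrofurans together, then the seven-membered ring last.

The route is written for the enantiomer of Rh2(PTAD)4, dirhodium tetrakis[(1-adamantyl)(phthalimido)acetate], that gives the (3R,5R) rings of 9.

Labels: 9, 14 and 15 use benzo[1,2-b:5,4-b']difuran numbering (C2/C6 carry the 4-oxyphenyl rings, C3/C5 the 3,5-dioxyphenyl rings, C4 the bromine or the arm). In the target these atoms are C7a/C7c and C8a/C8c, the arm is C8b (CH2)–C7b (CH), and ring C is the 3,5-dihydroxyphenyl ring on C8c (C9c–C14c).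

**Step 1**
Reactants: 1 1-bromo-3,5-dimethoxybenzene; 2 3,5-dimethoxybenzoyl chloride (2.4 equiv)
Product: 4 (2-bromo-4,6-dihydroxy-1,3-phenylene)bis[(3,5-dimethoxyphenyl)methanone], via hexamethoxy bis-ketone 3 (not isolated)
Conditions: AlCl3 (2.6 equiv), ClCH2CH2Cl, 0 °C → rt; then AlCl3 (4 equiv), 50 °C; 1 M HCl work-up
Reagents that add atoms: none
Why: Two-fold Friedel–Crafts acylation at the two C–H positions para to a methoxy group and ortho to bromine (the site between the methoxy groups is blocked, and the first aroyl group is twisted out of conjugation so it deactivates little), followed by chelation-controlled demethylation in which AlCl3 bound to each new carbonyl cleaves only the ortho methyl ether, so the four distal methoxy groups stay; no stereocentre is formed.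

**Step 2**
Reactants: 4 (2-bromo-4,6-dihydroxy-1,3-phenylene)bis[(3,5-dimethoxyphenyl)methanone]; 5 4-methoxybenzyl chloride (2.5 equiv)
Product: 6 {2-bromo-4,6-bis[(4-methoxybenzyl)oxy]-1,3-phenylene}bis[(3,5-dimethoxyphenyl)methanone]
Conditions: K2CO3 (4 equiv), DMF, 60 °C
Reagents that add atoms: none
Why: Williamson ether synthesis (SN2 of the two phenoxides on the reactive benzylic chloride); the two benzyl groups are not protecting groups but supply C2/C6 and their 4-oxyphenyl rings; no stereocentre is formed.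

**Step 3**
Reactants: 6 {2-bromo-4,6-bis[(4-methoxybenzyl)oxy]-1,3-phenylene}bis[(3,5-dimethoxyphenyl)methanone]
Product: 7 the dihydrazone of 6, 3-bromo-2,4-bis[hydrazinylidene(3,5-dimethoxyphenyl)methyl]-1,5-bis[(4-methoxybenzyl)oxy]benzene (C=N geometry not defined)
Conditions: N2H4·H2O (40 equiv), AcOH (0.5 equiv), n-BuOH, 120 °C, sealed tube
Reagents that add atoms: hydrazine (as the monohydrate), NN
Why: Hydrazone condensation, pushed with a large excess of hydrazine, acid catalysis and heat because both diaryl ketones are di-ortho-substituted; the aryl bromide and all ethers are inert, and no stereocentre is formed.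

**Step 4**
Reactants: 7 the dihydrazone of 6
Product: 9 (2S,3R,5R,6S)-4-bromo-3,5-bis(3,5-dimethoxyphenyl)-2,6-bis(4-methoxyphenyl)-2,3,5,6-tetrahydrobenzo[1,2-b:5,4-b']difuran (both rings 2,3-cis), via bis(diazo) compound 8 (not isolated)
Conditions: MnO2 (10 equiv), CH2Cl2, 0 °C, filter; then slow addition to Rh2(PTAD)4 (2 mol %; enantiomer chosen for the drawn configuration), CH2Cl2, −20 → 0 °C
Reagents that add atoms: none
Why: MnO2 dehydrogenates each hydrazone to a diaryldiazomethane, and the chiral dirhodium tetracarboxylate converts each into a donor/donor rhodium carbene that undergoes enantioselective intramolecular 1,5 C–H insertion into the neighbouring ArCH2–O group (the only C–H in 1,5 relation, bromine blocking the other side), closing both dihydrofuran rings in one operation; the catalyst fixes C3 and C5 as R, the concerted insertion gives the 2,3-cis rings, and two independent catalyst-controlled events raise the ee of the C2-symmetric product while the mismatched minor product is a separable meso diastereomer.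

**Step 5**
Reactants: 10 2,4-dimethoxybenzaldehyde; 11 bis(4,4,5,5-tetramethyl-1,3,2-dioxaborolan-2-yl)methane (1.2 equiv)
Product: 13 (E)-2-[2-(2,4-dimethoxyphenyl)ethenyl]-4,4,5,5-tetramethyl-1,3,2-dioxaborolane, via lithiated bis-boronate 12 (not isolated)
Conditions: LiTMP (lithium 2,2,6,6-tetramethylpiperidide, 1.2 equiv), THF, 0 °C; then 10, −78 °C → rt
Reagents that add atoms: none
Why: Boron–Wittig olefination: the α-boryl carbanion adds to the aldehyde and syn B–O elimination gives the E-vinylboronate; no stereocentre is formed, and the alkene geometry is erased in step 7 in any case.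

**Step 6**
Reactants: 9 the cis,cis bromide; 13 the (E)-styrylboronate (1.8 equiv)
Product: 14 (2S,3R,5R,6S)-4-[(E)-2-(2,4-dimethoxyphenyl)ethenyl]-3,5-bis(3,5-dimethoxyphenyl)-2,6-bis(4-methoxyphenyl)-2,3,5,6-tetrahydrobenzo[1,2-b:5,4-b']difuran
Conditions: Pd(OAc)2 (5 mol %), 2-dicyclohexylphosphino-2',6'-dimethoxybiphenyl (SPhos, 10 mol %), K3PO4 (3 equiv), toluene/H2O 10:1, 90 °C
Reagents that add atoms: none
Why: Suzuki–Miyaura coupling, in which the bulky electron-rich biarylphosphine lets zerovalent palladium insert into the di-ortho-substituted electron-rich aryl bromide, and the mild phosphate base leaves the four benzylic stereocentres untouched.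

**Step 7**
Reactants: 14 the octamethyl stilbene
Product: 16 CNP0154047.1, the (7aR,8aR,7bR,7cR,8cR) octaphenol, via all-trans octaphenol stilbene 15 (not isolated)
Conditions: BBr3 (24 equiv), CH2Cl2, −78 °C → rt; then MeOH, 0 °C → rt; H2O
Reagents that add atoms: none
Why: BBr3 cleaves all eight aryl methyl ethers and, as Lewis and Brønsted acid (HBr after the methanol quench), (a) reversibly ionises each benzylic C2–O bond to a para-oxybenzyl cation so both cis rings relax to the trans rings without touching C3/C5, and (b) protonates the stilbene at C8b to the 2,4-dioxybenzyl cation at C7b, which is captured by C10c of one of the two homotopic 3,5-dihydroxyphenyl rings (intramolecular Friedel–Crafts alkylation, seven-membered ring); C7b is set by substrate control, the aryl group going pseudo-equatorial and anti to the C8c–C7c bond (R), with reversible ionisation at this doubly activated position leading to the thermodynamic isomer.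

**Compound list**
1 | 1-bromo-3,5-dimethoxybenzene | COc1cc(Br)cc(OC)c1 | starting material
2 | 3,5-dimethoxybenzoyl chloride | COc1cc(cc(OC)c1)C(Cl)=O | starting material
3 | (2-bromo-4,6-dimethoxy-1,3-phenylene)bis[(3,5-dimethoxyphenyl)methanone] | COc1cc(OC)c(C(=O)c2cc(OC)cc(OC)c2)c(Br)c1C(=O)c1cc(OC)cc(OC)c1 | intermediate (not isolated)
4 | (2-bromo-4,6-dihydroxy-1,3-phenylene)bis[(3,5-dimethoxyphenyl)methanone] | Oc1cc(O)c(C(=O)c2cc(OC)cc(OC)c2)c(Br)c1C(=O)c1cc(OC)cc(OC)c1 | intermediate
5 | 4-methoxybenzyl chloride | COc1ccc(CCl)cc1 | starting material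
6 | {2-bromo-4,6-bis[(4-methoxybenzyl)oxy]-1,3-phenylene}bis[(3,5-dimethoxyphenyl)methanone] | COc1ccc(COc2cc(OCc3ccc(OC)cc3)c(C(=O)c3cc(OC)cc(OC)c3)c(Br)c2C(=O)c2cc(OC)cc(OC)c2)cc1 | intermediate
7 | dihydrazone of 6 | COc1ccc(COc2cc(OCc3ccc(OC)cc3)c(C(=NN)c3cc(OC)cc(OC)c3)c(Br)c2C(=NN)c2cc(OC)cc(OC)c2)cc1 | intermediate
8 | 3-bromo-2,4-bis[diazo(3,5-dimethoxyphenyl)methyl]-1,5-bis[(4-methoxybenzyl)oxy]benzene | COc1ccc(COc2cc(OCc3ccc(OC)cc3)c(C(=[N+]=[N-])c3cc(OC)cc(OC)c3)c(Br)c2C(=[N+]=[N-])c2cc(OC)cc(OC)c2)cc1 | intermediate (not isolated)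
9 | (2S,3R,5R,6S)-4-bromo-3,5-bis(3,5-dimethoxyphenyl)-2,6-bis(4-methoxyphenyl)-2,3,5,6-tetrahydrobenzo[1,2-b:5,4-b']difuran, both rings cis | COc1ccc([C@H]2Oc3cc4c(c(Br)c3[C@H]2c2cc(OC)cc(OC)c2)[C@@H](c2cc(OC)cc(OC)c2)[C@@H](c2ccc(OC)cc2)O4)cc1 | intermediate
10 | 2,4-dimethoxybenzaldehyde | COc1ccc(C=O)c(OC)c1 | starting material
11 | bis(4,4,5,5-tetramethyl-1,3,2-dioxaborolan-2-yl)methane | CC1(C)OB(CB2OC(C)(C)C(C)(C)O2)OC1(C)C | starting material
12 | lithium bis(4,4,5,5-tetramethyl-1,3,2-dioxaborolan-2-yl)methanide | [Li+].[CH-](B1OC(C)(C)C(C)(C)O1)B1OC(C)(C)C(C)(C)O1 | intermediate (not isolated)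
13 | (E)-2-[2-(2,4-dimethoxyphenyl)ethenyl]-4,4,5,5-tetramethyl-1,3,2-dioxaborolane | COc1ccc(/C=C/B2OC(C)(C)C(C)(C)O2)c(OC)c1 | intermediate
14 | (2S,3R,5R,6S)-4-[(E)-2-(2,4-dimethoxyphenyl)ethenyl]-3,5-bis(3,5-dimethoxyphenyl)-2,6-bis(4-methoxyphenyl)-2,3,5,6-tetrahydrobenzo[1,2-b:5,4-b']difuran, both rings cis | COc1ccc([C@H]2Oc3cc4c(c(/C=C/c5ccc(OC)cc5OC)c3[C@H]2c2cc(OC)cc(OC)c2)[C@@H](c2cc(OC)cc(OC)c2)[C@@H](c2ccc(OC)cc2)O4)cc1 | intermediate
15 | (2R,3R,5R,6R)-4-[(E)-2-(2,4-dihydroxyphenyl)ethenyl]-3,5-bis(3,5-dihydroxyphenyl)-2,6-bis(4-hydroxyphenyl)-2,3,5,6-tetrahydrobenzo[1,2-b:5,4-b']difuran, both rings trans | Oc1ccc([C@@H]2Oc3cc4c(c(/C=C/c5ccc(O)cc5O)c3[C@H]2c2cc(O)cc(O)c2)[C@@H](c2cc(O)cc(O)c2)[C@H](c2ccc(O)cc2)O4)cc1 | intermediate (not isolated)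
16 | CNP0154047.1, (7aR,8aR,7bR,7cR,8cR): compound 15 in which C8b is CH2 and C7b (bearing the 2,4-dihydroxyphenyl ring, cis to H-8c) is bonded to C10c of the 3,5-dihydroxyphenyl ring on C8c, closing the seven-membered ring; both dihydrofurans trans | Oc1ccc([C@@H]2Oc3cc4c5c(c3[C@H]2c2cc(O)cc(O)c2)C[C@H](c2ccc(O)cc2O)c2c(O)cc(O)cc2[C@H]5[C@H](c2ccc(O)cc2)O4)cc1 | target

**Step count and risks**
Total steps: 7. Longest linear sequence: 6 (steps 1, 2, 3, 4, 6, 7); step 5 is a one-step side branch.

The three steps most likely to fail are 7, 4 and 3.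

Step 7 asks one acid operation to do eight demethylations, two epimerisations and the ring closure. The opened dihydrofuran cations can instead lose H-3 (ring-opened stilbenes), and the C7b configuration rests on substrate control. The fallback sets out from 14 and comes back at 16, separating ring closure from deprotection. Methanesulfonic acid in CH2Cl2 at 0 °C, which does not cleave aryl methyl ethers, brings about the cis-to-trans epimerisation and the Friedel–Crafts closure to give the octamethyl ether of the target F7. This compound is stable, so its diastereomers can be separated and characterised. Sodium ethanethiolate (NaSEt) in DMF at 140 °C then removes the eight methyl groups by SN2 attack at methyl with no acid present, giving 16.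

Step 4 generates two carbenes that are each flanked by bromine and an alkoxy group, which may erode yield or selectivity or favour azine formation from the bis-diazo compound. The fallback sets out from 6 and comes back at 9, closing the rings one at a time. Condensation under the step 3 conditions, stopped near half conversion, gives the mono-hydrazone F2 (6 and 7 are recycled). MnO2 gives the mono-diazo ketone F3 (not isolated), and the same dirhodium catalyst closes the first ring to the cis-dihydrobenzofuran ketone F4; the remaining benzophenone is inert to the carbene. The second ketone is then condensed to the hydrazone F5, oxidised to the diazo compound F6 (not isolated) and inserted to give 9. The mismatched diastereomer can be removed after each ring closure.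

Step 3 may stall because both ketones are di-ortho-substituted. The fallback sets out from 6 and comes back at 7. Lawesson's reagent in toluene at 110 °C converts both carbonyl groups into the bis(thioketone) F1. The C=S carbon is far more electrophilic and exchanges sulfur for nitrogen with hydrazine hydrate in THF/EtOH at room temperature, with loss of H2S, giving 7 without forcing conditions.

**Further compounds**
F1 | step 3 | {2-bromo-4,6-bis[(4-methoxybenzyl)oxy]-1,3-phenylene}bis[(3,5-dimethoxyphenyl)methanethione] | COc1ccc(COc2cc(OCc3ccc(OC)cc3)c(C(=S)c3cc(OC)cc(OC)c3)c(Br)c2C(=S)c2cc(OC)cc(OC)c2)cc1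
F2 | step 4 | mono-hydrazone of 6 (one C=O, one C=N–NH2) | COc1ccc(COc2cc(OCc3ccc(OC)cc3)c(C(=O)c3cc(OC)cc(OC)c3)c(Br)c2C(=NN)c2cc(OC)cc(OC)c2)cc1
F3 | step 4 | mono-diazo ketone from F2 | COc1ccc(COc2cc(OCc3ccc(OC)cc3)c(C(=O)c3cc(OC)cc(OC)c3)c(Br)c2C(=[N+]=[N-])c2cc(OC)cc(OC)c2)cc1
F4 | step 4 | [(2S,3R)-4-bromo-3-(3,5-dimethoxyphenyl)-6-[(4-methoxybenzyl)oxy]-2-(4-methoxyphenyl)-2,3-dihydro-1-benzofuran-5-yl](3,5-dimethoxyphenyl)methanone, ring cis | COc1ccc([C@H]2Oc3cc(OCc4ccc(OC)cc4)c(C(=O)c4cc(OC)cc(OC)c4)c(Br)c3[C@H]2c2cc(OC)cc(OC)c2)cc1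
F5 | step 4 | hydrazone of F4 | COc1ccc([C@H]2Oc3cc(OCc4ccc(OC)cc4)c(C(=NN)c4cc(OC)cc(OC)c4)c(Br)c3[C@H]2c2cc(OC)cc(OC)c2)cc1
F6 | step 4 | diazo compound from F5 | COc1ccc([C@H]2Oc3cc(OCc4ccc(OC)cc4)c(C(=[N+]=[N-])c4cc(OC)cc(OC)c4)c(Br)c3[C@H]2c2cc(OC)cc(OC)c2)cc1
F7 | step 7 | octamethyl ether of 16, (7aR,8aR,7bR,7cR,8cR) | COc1ccc([C@@H]2Oc3cc4c5c(c3[C@H]2c2cc(OC)cc(OC)c2)C[C@H](c2ccc(OC)cc2OC)c2c(OC)cc(OC)cc2[C@H]5[C@H](c2ccc(OC)cc2)O4)cc1
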